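## Structural features

The target 24 is a 1,7-diarylheptanoid in which the C1 and C5 oxygens of the chain are tied into one oxane ring (O1, C2 to C6). Ring B (4-hydroxy-3,5-dimethoxyphenyl) sits directly on C6, ring A (4-hydroxy-3-methoxyphenyl) is joined to C2 through a CH2CH2 link, and C4 carries a free hydroxyl. The stereocentres C2, C4 and C6 alternate with CH2 groups, so none is adjacent to another; all three substituents are cis (2S,4R,6S) and therefore equatorial on one chair. The fragile parts are the two electron-rich free phenols and the C6–O1 bond, which is benzylic and para to the ring B oxygen and can open by acid ionisation, by quinone methide formation or by hydrogenolysis. The real difficulty is to set three remote stereocentres in one absolute sense while keeping five oxygen functions apart. The feature used here is that C2 lies two carbons from ring A: with a C=C bond between those carbons, C2 becomes the terminus of a 1-aryl-allyl (cinnamyl) system that ionises easily and reversibly when ring A has a para alkoxy group. O1–C2 can then be closed last by the C6 hydroxyl under equilibrium conditions, which favour exactly the all-equatorial arrangement. Ring B has both methoxy groups meta to C6 and can be switched off electronically by acylating its para oxygen.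

## Logic of the disconnections

Ring numbering is that of 24; open-chain compounds use heptane numbering, in which chain C1, C3 and C5 become ring C6, C4 and C2.

24 to 23: the acyl–oxygen bond of the ring B ester is cut. The acyl group is what keeps the C6–O1 bond closed in the cationic and reductive steps, so it is removed last. Nothing is gained in skeleton. The forward methanolysis must be mild enough for a para-hydroxybenzyl ether.

23 to 22 to 21: the two benzyl–oxygen bonds (ring A phenol, C4 oxygen) are cut, then the C=C bond between C2 and ring A is restored. This puts all hydrogen-labile groups into one operation and makes C2 allylic. The forward hydrogenation must saturate the alkene before the allylic ring bond can be cleaved, and must not cleave the C2–O1 or C6–O1 bonds.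

21 to 18: the O1–C2 bond is cut. The oxane becomes an acyclic chain with a free C1 hydroxyl and an allylic C5 carbinol. One ring and one stereocentre are removed, and the C5 configuration and alkene geometry of 18 become irrelevant. The forward step must ionise only at C5–C7, close only to the six-membered ring, and equilibrate at C2.

18 to 17, then to 12 and 15: the silicon–oxygen bond at the C1 oxygen is cut, then the C5–C6 bond. The chain divides into a ring B aldehyde carrying both fixed stereocentres and a ring A alkenyl iodide. The forward coupling may be unselective at C5 but must spare the aryl ester, which speaks against strongly basic organometallic reagents used in excess.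

15 to 14 to 13: the C=C bond is cut back to the aldehyde carbon (one-carbon homologation) and the benzyl–oxygen bond of ring A is cut. This reaches a commodity phenolic aldehyde. Alkene geometry matters little, because it equilibrates in the key step and is hydrogenated later.

12 to 10 to 9 to 7: the aldehyde carbon is traced to a terminal alkene, the C3 benzyl–oxygen bond is cut, and the C3–C4 bond is cut to an allyl unit and a C3 aldehyde. The forward allylation must place the C3 oxygen anti to the C1 oxygen by reagent control. The benzylation must avoid alkoxides, which would attack the aryl ester and move the silyl group. The C1 oxygen must be masked throughout so that only the C3 oxygen is benzylated.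

7 to 5 to 4 to 2 to 1: the same three operations once more (alkene for aldehyde, silicon–oxygen bond, C1–C2 bond to an allyl unit and the aryl aldehyde), then the acyl–oxygen bond. The forward allylation sets the absolute configuration of the whole molecule at C1, and its work-up must spare the aryl ester.

## Other disconnections considered

Alternative 1: The cut is the O1–C6 bond, on the ring B side of the ring oxygen. Ag2O would oxidise the free 4-alkyl-2,6-dimethoxyphenol of the (3S,5S)-anti-diol A1 to the para-quinone methide A2. The C5 hydroxyl would then add to the methide carbon in a 6-exo closure to give A3, the ring A benzyl ether of 24.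
- In favour: it follows the likely biogenesis. Ring B needs no protecting group and the C4 hydroxyl no ether, so A3 is one hydrogenolysis from 24. A1 has no benzylic stereocentre, only an anti-1,3-diol.
- Against: addition of an alcohol to a quinone methide would be reversed only by base-induced elimination, so C6 would be set essentially kinetically. A2 can also isomerise irreversibly by proton loss next to the methide carbon, or be captured intermolecularly. A3 is still a 4-alkyl-2,6-dimethoxyphenol with a benzylic hydrogen and is open to a second oxidation.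
- Comparison: both plans close the same ring by C–O bond formation, from opposite ends. Both set two centres beforehand and create the third in the cyclisation, so they are equal there. On step economy the alternative is better: no silyl ether on and off, no acyl group, one final deprotection. On mechanism the chosen plan has error correction at the new centre and never exposes a free electron-rich phenol to an oxidant.

Alternative 2: The cut is the C2–C3 carbon–carbon bond. Bu3SnH with an initiator would cleave the C–I bond of A4 homolytically. The radical centre at C3 would add 6-exo to the β-carbon of the (E)-β-alkoxy enone built on the C6 oxygen, giving A5 with C2 cis to C6 through a chair transition state.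
- In favour: a ring C–C bond forms under neutral conditions, and cis selectivity for this acceptor type is dependable. No cation is involved, so ring B can be a plain benzyl ether and both phenols are freed together. On protecting-group simplicity at ring B it is better than the chosen plan.
- Against: selectivity at C2 is kinetic and irreversible. A5 carries an aryl ketone next to ring A; reducing it to CH2 costs extra steps and, by hydrogenolysis, competes with cleavage of C6–O1. The C4 silyl ether needs its own deprotection, and stoichiometric tin must be removed.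
- Comparison: the material needed before the key step is comparable, and the plans are equal in centres set beforehand (two) and created in the key step (one). The alternative is longer after the key step and cannot correct C2. The chosen plan carries the side chain at the right oxidation level throughout.

Alternative 3: The cut is the C5–C6 carbon–carbon bond. DDQ would remove hydride from the benzylic CH2 of the ring B benzyl ether A6, and the enol acetate would attack the cationic benzylic carbon through a chair transition state to give the cis-2,6-disubstituted oxan-4-one A7. Axial hydride reduction of the ketone and two deprotections would follow.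
- In favour: a C–C bond is made by C–H functionalisation and A6 is assembled convergently. Only C2 needs asymmetric synthesis, since C6 comes from the cyclisation and C4 from substrate-controlled reduction; one reagent-controlled centre against two is better than the chosen plan. Ring A is saturated from the outset, so no alkene is hydrogenated next to a ring C–O bond.
- Against: ring A must be kept electron-poor (pivalate) so that DDQ leaves its benzylic CH2 alone. A7 keeps an oxidisable benzylic C6–H on the electron-rich ring. The C4 configuration depends on a later reduction, and the enol acetate needs an extra metal-catalysed step.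
- Comparison: both plans pass through a stabilised cation, with the rings in opposite roles. There ring B is electron-rich to help ionisation and the centres are fixed kinetically; here ring B is electron-poor to prevent ionisation and the centre is fixed by equilibrium. Step counts should be about equal, and the endgame is the same in kind.

Key step: step 12

Remark on the chemistry: (−)-Ipc2B(allyl), the reagent from (+)-α-pinene, is taken to deliver allyl to the Si face of an aldehyde (S carbinol from an aryl aldehyde) and (+)-Ipc2B(allyl) to the Re face; if the sense were the opposite, the two antipodes would change places between steps 2 and 5.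

Check of configurations: 18 is 1S,3R (both C5 epimers); 21 is 2R,4R,6S; 22, 23 and 24 are 2S,4R,6S. The geometry is the same at every centre; the letter at C2 changes on hydrogenation only through CIP priorities, as does the letter at C3 between 10, 12 and 17. Three design points govern the approach to 18:
- the two allylations use opposite reagent antipodes to give the anti relationship;
- the C1 hydroxyl is masked (silyl ether) while the C3 hydroxyl is benzylated;
- benzylation and aldehyde coupling are non-basic to spare the aryl pivalate.

## Route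

Step 1
Reactants: 1 syringaldehyde
Product: 2 4-formyl-2,6-dimethoxyphenyl pivalate
Conditions: PivCl, Et3N, DMAP (cat.), CH2Cl2, 0 °C to rt
Reagents that add atoms: pivaloyl chloride, CC(C)(C)C(Cl)=O
Why: O-acylation of a phenol; the hindered aryl pivalate withdraws the para lone pair of ring B and is the most robust simple aryl ester for the steps that follow.

Step 2
Reactants: 2 4-formyl-2,6-dimethoxyphenyl pivalate
Product: 4 4-[(1S)-1-hydroxybut-3-en-1-yl]-2,6-dimethoxyphenyl pivalate, via diisopinocampheylborinate ester 3 (not isolated)
Conditions: (−)-Ipc2B(allyl), Et2O, −78 °C; then MeOH, pH 7 phosphate buffer, 30% H2O2, 0 °C to rt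
Reagents that add atoms: (−)-B-allyldiisopinocampheylborane, C=CCB([C@@H]1C[C@@H]2C[C@H]([C@H]1C)C2(C)C)[C@@H]1C[C@@H]2C[C@H]([C@H]1C)C2(C)C
Why: Brown allylation through a closed chair transition state with the aryl group equatorial; the isopinocampheyl groups direct allyl to the Si face, which gives the S carbinol (target C6). The ester is inert to the allylborane and buffered peroxide cleaves borinate 3 without hydroxide.

Step 3
Reactants: 4 4-[(1S)-1-hydroxybut-3-en-1-yl]-2,6-dimethoxyphenyl pivalate
Product: 5 4-[(1S)-1-(tert-butyldimethylsilyloxy)but-3-en-1-yl]-2,6-dimethoxyphenyl pivalate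
Conditions: TBSOTf, 2,6-lutidine, CH2Cl2, −78 to 0 °C
Reagents that add atoms: tert-butyldimethylsilyl triflate, CC(C)(C)[Si](C)(C)OS(=O)(=O)C(F)(F)F
Why: Silylation with a non-nucleophilic base, so the aryl ester is not attacked; the silyl ether marks the C1 oxygen as the one to be freed for the ring closure.

Step 4
Reactants: 5 4-[(1S)-1-(tert-butyldimethylsilyloxy)but-3-en-1-yl]-2,6-dimethoxyphenyl pivalate
Product: 7 4-[(1S)-1-(tert-butyldimethylsilyloxy)-3-oxopropyl]-2,6-dimethoxyphenyl pivalate, via vicinal diol 6 (not isolated)
Conditions: OsO4 (cat.), NaIO4, 2,6-lutidine, 1,4-dioxane/H2O (3:1), rt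
Reagents that add atoms: osmium tetroxide (delivers the oxygen), O=[Os](=O)(=O)=O; sodium periodate (replenishes it), [Na+].[O-]I(=O)(=O)=O
Why: Lemieux–Johnson cleavage, dihydroxylation to diol 6 and periodate cleavage in one flask; preferred to ozone because ring B is electron-rich, and 2,6-lutidine suppresses over-oxidation. No stereocentre is touched.

Step 5
Reactants: 7 4-[(1S)-1-(tert-butyldimethylsilyloxy)-3-oxopropyl]-2,6-dimethoxyphenyl pivalate
Product: 9 4-[(1S,3R)-1-(tert-butyldimethylsilyloxy)-3-hydroxyhex-5-en-1-yl]-2,6-dimethoxyphenyl pivalate, via diisopinocampheylborinate ester 8 (not isolated)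
Conditions: (+)-Ipc2B(allyl), Et2O, −78 °C; then MeOH, pH 7 phosphate buffer, 30% H2O2, 0 °C to rt
Reagents that add atoms: (+)-B-allyldiisopinocampheylborane, C=CCB([C@H]1C[C@H]2C[C@@H]([C@@H]1C)C2(C)C)[C@H]1C[C@H]2C[C@@H]([C@@H]1C)C2(C)C
Why: Second Brown allylation with the antipodal reagent, so allyl enters the Re face and the new carbinol (target C4) is 3R, anti to the C1 silyloxy group. Control is by the reagent; the remote silyloxy group has little bias of its own.

Step 6
Reactants: 9 4-[(1S,3R)-1-(tert-butyldimethylsilyloxy)-3-hydroxyhex-5-en-1-yl]-2,6-dimethoxyphenyl pivalate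
Product: 10 4-[(1S,3R)-3-(benzyloxy)-1-(tert-butyldimethylsilyloxy)hex-5-en-1-yl]-2,6-dimethoxyphenyl pivalate
Conditions: 2-benzyloxy-1-methylpyridinium triflate, MgO, PhCF3, 85 °C
Reagents that add atoms: 2-benzyloxy-1-methylpyridinium triflate, C[n+]1ccccc1OCc1ccccc1.[O-]S(=O)(=O)C(F)(F)F
Why: Benzyl transfer from the pyridinium salt under neutral conditions with MgO as acid scavenger; no alkoxide is formed, so the aryl pivalate is not attacked and the silyl group cannot migrate from the C1 to the C3 oxygen.

Step 7
Reactants: 10 4-[(1S,3R)-3-(benzyloxy)-1-(tert-butyldimethylsilyloxy)hex-5-en-1-yl]-2,6-dimethoxyphenyl pivalate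
Product: 12 4-[(1S,3S)-3-(benzyloxy)-1-(tert-butyldimethylsilyloxy)-5-oxopentyl]-2,6-dimethoxyphenyl pivalate, via vicinal diol 11 (not isolated)
Conditions: OsO4 (cat.), NaIO4, 2,6-lutidine, 1,4-dioxane/H2O (3:1), rt
Reagents that add atoms: osmium tetroxide (delivers the oxygen), O=[Os](=O)(=O)=O; sodium periodate (replenishes it), [Na+].[O-]I(=O)(=O)=O
Why: Lemieux–Johnson cleavage as in step 4; benzyl ether, silyl ether and aryl ester are inert. The geometry at C3 is unchanged (the letter becomes S through CIP priorities); the β-benzyloxy aldehyde is used without delay.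

Step 8
Reactants: 13 vanillin
Product: 14 4-(benzyloxy)-3-methoxybenzaldehyde
Conditions: BnBr, K2CO3, DMF, rt
Reagents that add atoms: benzyl bromide, BrCc1ccccc1
Why: Williamson etherification of the phenol; the para benzyloxy group later stabilises the allyl cation and leaves in the final hydrogenation. Compound 14 is also a catalogue item, so this step can be skipped.

Step 9
Reactants: 14 4-(benzyloxy)-3-methoxybenzaldehyde
Product: 15 1-(benzyloxy)-4-[(E)-2-iodoethenyl]-2-methoxybenzene
Conditions: CHI3, CrCl2, THF, 0 °C to rt
Reagents that add atoms: iodoform, IC(I)I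
Why: Takai olefination; the geminal dichromium carbenoid adds to the aldehyde and anti elimination should give mainly the E-alkenyl iodide. Geometric purity is not critical, since the alkene equilibrates in step 12 and is hydrogenated in step 13.

Step 10
Reactants: 12 4-[(1S,3S)-3-(benzyloxy)-1-(tert-butyldimethylsilyloxy)-5-oxopentyl]-2,6-dimethoxyphenyl pivalate; 15 1-(benzyloxy)-4-[(E)-2-iodoethenyl]-2-methoxybenzene
Product: 17 4-[(1S,3R,6E)-3-(benzyloxy)-7-[4-(benzyloxy)-3-methoxyphenyl]-1-(tert-butyldimethylsilyloxy)-5-hydroxyhept-6-en-1-yl]-2,6-dimethoxyphenyl pivalate (both C5 epimers), via alkenylchromium dichloride 16 (not isolated)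
Conditions: CrCl2, NiCl2 (cat.), DMSO, rt
Reagents that add atoms: none
Why: Nozaki–Hiyama–Kishi coupling; nickel inserts into the C–I bond, transmetalation gives alkenylchromium 16, which adds only to the aldehyde and leaves esters and ethers alone. C5 forms as both epimers, which is immaterial because C5 is ionised in step 12.

Step 11
Reactants: 17 4-[(1S,3R,6E)-3-(benzyloxy)-7-[4-(benzyloxy)-3-methoxyphenyl]-1-(tert-butyldimethylsilyloxy)-5-hydroxyhept-6-en-1-yl]-2,6-dimethoxyphenyl pivalate
Product: 18 4-[(1S,3R,6E)-3-(benzyloxy)-7-[4-(benzyloxy)-3-methoxyphenyl]-1,5-dihydroxyhept-6-en-1-yl]-2,6-dimethoxyphenyl pivalate (both C5 epimers)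
Conditions: TBAF, AcOH (1:1), THF, 0 °C to rt
Reagents that add atoms: none
Why: Fluoride cleavage of the silyl ether, buffered with acetic acid so that neither the aryl pivalate (base) nor the ionisable cinnamyl alcohol (acid) is at risk; chromatography on base-washed silica is advisable.

Step 12
Reactants: 18 4-[(1S,3R,6E)-3-(benzyloxy)-7-[4-(benzyloxy)-3-methoxyphenyl]-1,5-dihydroxyhept-6-en-1-yl]-2,6-dimethoxyphenyl pivalate
Product: 21 (2R,4R,6S)-4-(benzyloxy)-2-{(E)-2-[4-(benzyloxy)-3-methoxyphenyl]ethenyl}-6-[3,5-dimethoxy-4-(pivaloyloxy)phenyl]oxane, via allylic perrhenate ester 19 (not isolated), via allyl cation perrhenate ion pair 20 (not isolated)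
Conditions: Re2O7 (5 mol%), CH2Cl2, rt
Reagents that add atoms: none
Why: Re2O7 converts the allylic hydroxyl of 18 into perrhenate ester 19, which ionises to the para-benzyloxy-stabilised allyl cation 20 or transposes by a [3,3] shift; both C5 epimers and both alkene geometries feed the same cation, so the step is stereoconvergent. The closest known reaction type is the Re2O7-mediated allylic alcohol transposition with capture by a pendant hydroxyl that gives 2,6-cis tetrahydropyrans under thermodynamic control. The C1 hydroxyl adds to the nearer allyl terminus (target C2) in a 6-exo-trig closure that forms O1–C2; attack at the benzylic terminus would need an eight-membered ring, and the C3 oxygen is blocked as a benzyl ether. The new centre C2 is not fixed kinetically: 21 is itself a cinnamyl ether and re-ionises under the catalyst, so C2 epimers and transposed or intermolecular ethers should drain into the chair with styryl, benzyloxy and aryl groups all equatorial, as dictated by C4 and C6. The selectivity needed is ionisation at C5–C7 and not at the benzylic C1 (target C6); ring B has its para oxygen as a pivalate and both methoxy groups meta to C1, so that C–O bond should stay closed and C6 keeps its S configuration. Should C6 ionise occasionally, the non-ionisable C4 centre would still direct the equilibrium to the same all-cis enantiomer. The E-alkene is the thermodynamic geometry of the conjugated product.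

Step 13
Reactants: 21 (2R,4R,6S)-4-(benzyloxy)-2-{(E)-2-[4-(benzyloxy)-3-methoxyphenyl]ethenyl}-6-[3,5-dimethoxy-4-(pivaloyloxy)phenyl]oxane
Product: 23 (2S,4R,6S)-6-[3,5-dimethoxy-4-(pivaloyloxy)phenyl]-2-[2-(4-hydroxy-3-methoxyphenyl)ethyl]oxan-4-ol, via saturated oxane bis(benzyl ether) 22 (not isolated)
Conditions: H2 (1 atm), 10% Pd/C, EtOAc/EtOH, rt
Reagents that add atoms: none
Why: Heterogeneous catalytic hydrogenation should saturate the conjugated alkene first, which gives 22 in the flask, and hydrogenolysis of both O-benzyl bonds follows; the ring C6–O1 bond sits on an acylated, less electron-rich ring and should resist under neutral conditions. No stereocentre changes; the letter at C2 goes from R to S only through CIP priorities.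

Step 14
Reactants: 23 (2S,4R,6S)-6-[3,5-dimethoxy-4-(pivaloyloxy)phenyl]-2-[2-(4-hydroxy-3-methoxyphenyl)ethyl]oxan-4-ol
Product: 24 (2S,4R,6S)-6-(4-hydroxy-3,5-dimethoxyphenyl)-2-[2-(4-hydroxy-3-methoxyphenyl)ethyl]oxan-4-ol
Conditions: K2CO3, MeOH (degassed), rt; aq. NH4Cl work-up
Reagents that add atoms: none
Why: Base-mediated transesterification of the aryl ester to methyl pivalate; ethers and the oxane are inert and exclusion of air protects the phenoxides. If the ring B phenoxide opened C6–O1 reversibly through its quinone methide, re-closure would favour the same all-equatorial isomer.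

## Compound list

1 | syringaldehyde (4-hydroxy-3,5-dimethoxybenzaldehyde) | COc1cc(C=O)cc(OC)c1O | starting material
2 | 4-formyl-2,6-dimethoxyphenyl pivalate | COc1cc(C=O)cc(OC)c1OC(=O)C(C)(C)C | intermediate
3 | (1S)-1-[3,5-dimethoxy-4-(pivaloyloxy)phenyl]but-3-en-1-yl diisopinocampheylborinate (Ipc groups of the (+)-α-pinene series) | C=CC[C@@H](c1cc(OC)c(OC(=O)C(C)(C)C)c(OC)c1)OB([C@@H]1C[C@@H]2C[C@H]([C@H]1C)C2(C)C)[C@@H]1C[C@@H]2C[C@H]([C@H]1C)C2(C)C | intermediate (not isolated)
4 | 4-[(1S)-1-hydroxybut-3-en-1-yl]-2,6-dimethoxyphenyl pivalate | C=CC[C@@H](c1cc(OC)c(OC(=O)C(C)(C)C)c(OC)c1)O | intermediate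
5 | 4-[(1S)-1-(tert-butyldimethylsilyloxy)but-3-en-1-yl]-2,6-dimethoxyphenyl pivalate | C=CC[C@@H](c1cc(OC)c(OC(=O)C(C)(C)C)c(OC)c1)O[Si](C)(C)C(C)(C)C | intermediate
6 | 4-[(1S)-1-(tert-butyldimethylsilyloxy)-3,4-dihydroxybutyl]-2,6-dimethoxyphenyl pivalate (both C3 epimers) | OCC(O)C[C@@H](c1cc(OC)c(OC(=O)C(C)(C)C)c(OC)c1)O[Si](C)(C)C(C)(C)C | intermediate (not isolated)
7 | 4-[(1S)-1-(tert-butyldimethylsilyloxy)-3-oxopropyl]-2,6-dimethoxyphenyl pivalate | O=CC[C@@H](c1cc(OC)c(OC(=O)C(C)(C)C)c(OC)c1)O[Si](C)(C)C(C)(C)C | intermediate
8 | diisopinocampheylborinate of 9 at the C3 oxygen (Ipc groups of the (−)-α-pinene series) | C=CC[C@@H](OB([C@H]1C[C@H]2C[C@@H]([C@@H]1C)C2(C)C)[C@H]1C[C@H]2C[C@@H]([C@@H]1C)C2(C)C)C[C@@H](c1cc(OC)c(OC(=O)C(C)(C)C)c(OC)c1)O[Si](C)(C)C(C)(C)C | intermediate (not isolated)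
9 | 4-[(1S,3R)-1-(tert-butyldimethylsilyloxy)-3-hydroxyhex-5-en-1-yl]-2,6-dimethoxyphenyl pivalate (1,3-anti) | C=CC[C@@H](O)C[C@@H](c1cc(OC)c(OC(=O)C(C)(C)C)c(OC)c1)O[Si](C)(C)C(C)(C)C | intermediate
10 | 4-[(1S,3R)-3-(benzyloxy)-1-(tert-butyldimethylsilyloxy)hex-5-en-1-yl]-2,6-dimethoxyphenyl pivalate | C=CC[C@@H](OCc1ccccc1)C[C@@H](c1cc(OC)c(OC(=O)C(C)(C)C)c(OC)c1)O[Si](C)(C)C(C)(C)C | intermediate
11 | 4-[(1S,3R)-3-(benzyloxy)-1-(tert-butyldimethylsilyloxy)-5,6-dihydroxyhexyl]-2,6-dimethoxyphenyl pivalate (both C5 epimers) | OCC(O)C[C@@H](OCc1ccccc1)C[C@@H](c1cc(OC)c(OC(=O)C(C)(C)C)c(OC)c1)O[Si](C)(C)C(C)(C)C | intermediate (not isolated)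
12 | 4-[(1S,3S)-3-(benzyloxy)-1-(tert-butyldimethylsilyloxy)-5-oxopentyl]-2,6-dimethoxyphenyl pivalate | O=CC[C@@H](OCc1ccccc1)C[C@@H](c1cc(OC)c(OC(=O)C(C)(C)C)c(OC)c1)O[Si](C)(C)C(C)(C)C | intermediate
13 | vanillin (4-hydroxy-3-methoxybenzaldehyde) | COc1cc(C=O)ccc1O | starting material
14 | 4-(benzyloxy)-3-methoxybenzaldehyde | COc1cc(C=O)ccc1OCc1ccccc1 | intermediate
15 | 1-(benzyloxy)-4-[(E)-2-iodoethenyl]-2-methoxybenzene | COc1cc(/C=C/I)ccc1OCc1ccccc1 | intermediate
16 | {(E)-2-[4-(benzyloxy)-3-methoxyphenyl]ethenyl}chromium dichloride | COc1cc(/C=C/[Cr](Cl)Cl)ccc1OCc1ccccc1 | intermediate (not isolated)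
17 | 4-[(1S,3R,6E)-3-(benzyloxy)-7-[4-(benzyloxy)-3-methoxyphenyl]-1-(tert-butyldimethylsilyloxy)-5-hydroxyhept-6-en-1-yl]-2,6-dimethoxyphenyl pivalate (both C5 epimers) | COc1cc(/C=C/C(O)C[C@@H](OCc2ccccc2)C[C@@H](c2cc(OC)c(OC(=O)C(C)(C)C)c(OC)c2)O[Si](C)(C)C(C)(C)C)ccc1OCc1ccccc1 | intermediate
18 | 4-[(1S,3R,6E)-3-(benzyloxy)-7-[4-(benzyloxy)-3-methoxyphenyl]-1,5-dihydroxyhept-6-en-1-yl]-2,6-dimethoxyphenyl pivalate (both C5 epimers) | COc1cc(/C=C/C(O)C[C@@H](OCc2ccccc2)C[C@@H](c2cc(OC)c(OC(=O)C(C)(C)C)c(OC)c2)O)ccc1OCc1ccccc1 | intermediate
19 | C5 perrhenate ester of 18 | COc1cc(/C=C/C(O[Re](=O)(=O)=O)C[C@@H](OCc2ccccc2)C[C@@H](c2cc(OC)c(OC(=O)C(C)(C)C)c(OC)c2)O)ccc1OCc1ccccc1 | intermediate (not isolated)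
20 | (E)-1-aryl-allyl cation of 18 (C5 to C7) as its perrhenate ion pair | COc1cc(/C=C/[CH+]C[C@@H](OCc2ccccc2)C[C@@H](c2cc(OC)c(OC(=O)C(C)(C)C)c(OC)c2)O)ccc1OCc1ccccc1.[O-][Re](=O)(=O)=O | intermediate (not isolated)
21 | (2R,4R,6S)-4-(benzyloxy)-2-{(E)-2-[4-(benzyloxy)-3-methoxyphenyl]ethenyl}-6-[3,5-dimethoxy-4-(pivaloyloxy)phenyl]oxane (all-cis) | COc1cc(/C=C/[C@H]2C[C@@H](OCc3ccccc3)C[C@@H](c3cc(OC)c(OC(=O)C(C)(C)C)c(OC)c3)O2)ccc1OCc1ccccc1 | intermediate
22 | (2S,4R,6S)-4-(benzyloxy)-2-{2-[4-(benzyloxy)-3-methoxyphenyl]ethyl}-6-[3,5-dimethoxy-4-(pivaloyloxy)phenyl]oxane (all-cis) | COc1cc(CC[C@H]2C[C@@H](OCc3ccccc3)C[C@@H](c3cc(OC)c(OC(=O)C(C)(C)C)c(OC)c3)O2)ccc1OCc1ccccc1 | intermediate (not isolated)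
23 | (2S,4R,6S)-6-[3,5-dimethoxy-4-(pivaloyloxy)phenyl]-2-[2-(4-hydroxy-3-methoxyphenyl)ethyl]oxan-4-ol | COc1cc(CC[C@H]2C[C@@H](O)C[C@@H](c3cc(OC)c(OC(=O)C(C)(C)C)c(OC)c3)O2)ccc1O | intermediate
24 | (2S,4R,6S)-6-(4-hydroxy-3,5-dimethoxyphenyl)-2-[2-(4-hydroxy-3-methoxyphenyl)ethyl]oxan-4-ol | COc1cc(CC[C@H]2C[C@@H](O)C[C@@H](c3cc(OC)c(O)c(OC)c3)O2)ccc1O | target

## Step count and least certain steps

Total: 14 steps. Longest linear sequence: 12 steps (1 to 24 through steps 1 to 7 and 10 to 14); the ring A branch has 2 steps (8 and 9).

Step 12 (key step). Most likely to go wrong: incomplete equilibration at C2, so that 2,6-trans material persists; proton loss from the allyl cation to a conjugated diene; or ionisation at C1 despite the pivalate, followed by elimination. The fallback sets out from 17 and comes back to the route at 22. The allylic alcohol of 17 is oxidised with Dess–Martin periodinane to the C5 enone F1. Conjugate reduction with [(Ph3P)CuH]6 gives the saturated C5 ketone F2. Reductive etherification with Et3SiH and BiBr3 in MeCN cleaves the silyl ether in the flask and closes the δ-hydroxy ketone to a cyclic oxocarbenium ion; axial hydride delivery gives 22, which is isolated here and then debenzylated over Pd/C as in the second stage of step 13. This replaces thermodynamic C–O closure by kinetic hydride delivery and needs no styrenyl cation.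

Step 13. Most likely to go wrong: hydrogenolysis of the allylic C2–O1 bond before the alkene is saturated, or of the benzylic C6–O1 bond during the slower cleavage of the secondary benzyl ether; either opens the ring. The fallback sets out from 21 and comes back at 23. Diimide, generated from 2-nitrobenzenesulfonyl hydrazide and Et3N, saturates the alkene without touching C–O bonds, so that 22 is obtained and isolated. The two benzyl ethers of 22 are then removed over Pd/C in EtOAc, where no allylic ether remains, to give 23.

Step 6. Most likely to go wrong: C-benzylation of the electron-rich ring B by the benzyl cation equivalent, or sluggish O-benzylation of the hindered carbinol with thermal erosion of the silyl ether. The fallback sets out from 9 and comes back at 10. Silylation with TMSCl and Et3N gives the C3 trimethylsilyl ether F3. Reductive etherification with PhCHO, Et3SiH and catalytic TMSOTf at −78 °C then builds the benzyl ether from benzaldehyde by hydride reduction of an oxocarbenium ion, without a free benzyl cation, and gives 10.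

Step 10. Most likely to go wrong: slow metal insertion and transmetalation with the electron-rich alkenyl iodide, leading to protodehalogenation or homocoupling; and Lewis-acid-promoted β-elimination of benzyl alcohol from 12. The fallback sets out from 12 and 14 and comes back at 17. Vinylmagnesium bromide is added to 12 at −78 °C, where the hindered aryl pivalate should survive a small excess, to give the vinyl carbinol F4. Wittig methylenation of 14 (Ph3P=CH2) gives the styrene F5. Cross-metathesis of F4 with F5 under the second-generation Hoveyda–Grubbs catalyst forms the C6=C7 bond with E geometry and gives 17.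

## Further compounds

F1 | step 12 | 4-[(1S,3S,6E)-3-(benzyloxy)-7-[4-(benzyloxy)-3-methoxyphenyl]-1-(tert-butyldimethylsilyloxy)-5-oxohept-6-en-1-yl]-2,6-dimethoxyphenyl pivalate | COc1cc(/C=C/C(=O)C[C@@H](OCc2ccccc2)C[C@@H](c2cc(OC)c(OC(=O)C(C)(C)C)c(OC)c2)O[Si](C)(C)C(C)(C)C)ccc1OCc1ccccc1
F2 | step 12 | 4-[(1S,3S)-3-(benzyloxy)-7-[4-(benzyloxy)-3-methoxyphenyl]-1-(tert-butyldimethylsilyloxy)-5-oxoheptyl]-2,6-dimethoxyphenyl pivalate | COc1cc(CCC(=O)C[C@@H](OCc2ccccc2)C[C@@H](c2cc(OC)c(OC(=O)C(C)(C)C)c(OC)c2)O[Si](C)(C)C(C)(C)C)ccc1OCc1ccccc1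
F0 | step 13 | none | none
F3 | step 6 | 4-[(1S,3R)-1-(tert-butyldimethylsilyloxy)-3-(trimethylsilyloxy)hex-5-en-1-yl]-2,6-dimethoxyphenyl pivalate | C=CC[C@@H](O[Si](C)(C)C)C[C@@H](c1cc(OC)c(OC(=O)C(C)(C)C)c(OC)c1)O[Si](C)(C)C(C)(C)C
F4 | step 10 | 4-[(1S,3R)-3-(benzyloxy)-1-(tert-butyldimethylsilyloxy)-5-hydroxyhept-6-en-1-yl]-2,6-dimethoxyphenyl pivalate (both C5 epimers) | C=CC(O)C[C@@H](OCc1ccccc1)C[C@@H](c1cc(OC)c(OC(=O)C(C)(C)C)c(OC)c1)O[Si](C)(C)C(C)(C)C
F5 | step 10 | 1-(benzyloxy)-4-ethenyl-2-methoxybenzene | COc1cc(C=C)ccc1OCc1ccccc1
A1 | alternative 1 | (3S,5S)-7-[4-(benzyloxy)-3-methoxyphenyl]-1-(4-hydroxy-3,5-dimethoxyphenyl)heptane-3,5-diol | COc1cc(CC[C@H](O)C[C@@H](O)CCc2cc(OC)c(O)c(OC)c2)ccc1OCc1ccccc1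
A2 | alternative 1 | para-quinone methide of A1: 4-{(3S,5S)-7-[4-(benzyloxy)-3-methoxyphenyl]-3,5-dihydroxyheptylidene}-2,6-dimethoxycyclohexa-2,5-dien-1-one | COc1cc(CC[C@H](O)C[C@@H](O)CC=C2C=C(OC)C(=O)C(OC)=C2)ccc1OCc1ccccc1
A3 | alternative 1 | (2S,4R,6S)-2-{2-[4-(benzyloxy)-3-methoxyphenyl]ethyl}-6-(4-hydroxy-3,5-dimethoxyphenyl)oxan-4-ol | COc1cc(CC[C@H]2C[C@@H](O)C[C@@H](c3cc(OC)c(O)c(OC)c3)O2)ccc1OCc1ccccc1
A4 | alternative 2 | (E)-1-[4-(benzyloxy)-3-methoxyphenyl]-3-{[(1S,3S)-1-[4-(benzyloxy)-3,5-dimethoxyphenyl]-3-(tert-butyldimethylsilyloxy)-4-iodobutyl]oxy}prop-2-en-1-one | COc1cc(C(=O)/C=C/O[C@@H](C[C@@H](CI)O[Si](C)(C)C(C)(C)C)c2cc(OC)c(OCc3ccccc3)c(OC)c2)ccc1OCc1ccccc1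
A5 | alternative 2 | all-cis 1-[4-(benzyloxy)-3-methoxyphenyl]-2-{6-[4-(benzyloxy)-3,5-dimethoxyphenyl]-4-(tert-butyldimethylsilyloxy)oxan-2-yl}ethan-1-one | COc1cc(C(=O)C[C@H]2C[C@@H](O[Si](C)(C)C(C)(C)C)C[C@@H](c3cc(OC)c(OCc4ccccc4)c(OC)c3)O2)ccc1OCc1ccccc1
A6 | alternative 3 | (4S)-4-{[4-(benzyloxy)-3,5-dimethoxybenzyl]oxy}-6-[3-methoxy-4-(pivaloyloxy)phenyl]hex-1-en-2-yl acetate | COc1cc(CC[C@@H](CC(=C)OC(C)=O)OCc2cc(OC)c(OCc3ccccc3)c(OC)c2)ccc1OC(=O)C(C)(C)C
A7 | alternative 3 | (2S,6S)-2-[4-(benzyloxy)-3,5-dimethoxyphenyl]-6-{2-[3-methoxy-4-(pivaloyloxy)phenyl]ethyl}oxan-4-one | COc1cc(CC[C@H]2CC(=O)C[C@@H](c3cc(OC)c(OCc4ccccc4)c(OC)c3)O2)ccc1OC(=O)C(C)(C)C
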